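**Retrosynthetic overview**

1. Target 20 comes from its tetramethyl ether 19 (BBr3), and 19 from the macrocyclic bis(dithiane) 18 (Raney Ni); each CH2CH2 bridge is carried as ArC(1,3-dithiane)–CH2Ar'.
2. Key disconnection, and the only ring-forming event (the 17-membered macrocycle): the bond between the ring A dithiane carbon and the ring D benzylic carbon, closed by intramolecular alkylation of a 2-aryl-2-lithio-1,3-dithiane (masked acyl anion) on a benzylic chloride (16 to 18).
3. Second bridge (ring C dithiane carbon to ring B benzylic carbon): intermolecular alkylation of the dilithio dianion 13 with benzylic bromide 12.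
4. Both diaryl ethers: SNAr of the dithiane-bearing phenols 3 and 8 on 2- and 4-fluorobenzaldehyde. This also tells the four formyl carbons apart (two dithianes as nucleophiles, two CH2X as electrophiles).
5. Rings A to D are bought as benzaldehydes. Ring A is the 3-aryloxy-4,5-dioxygenated ring, ring B the para-phenylene, ring C the 2-aryloxy-3,4-dioxygenated ring, ring D the ortho-phenylene.

Assumption: the SMILES has no stereocentre and no stereodescriptor, and the 17-membered ring is taken as conformationally mobile, so no stereoselective step is needed.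

The route is a paper proposal; conditions and selectivities are reasoned from known reactivity and have not been run.

**Route**

Step 1
Reactants: 1 2-hydroxy-3,4-dimethoxybenzaldehyde; 2 propane-1,3-dithiol
Product: 3 6-(1,3-dithian-2-yl)-2,3-dimethoxyphenol
Conditions: BF3·OEt2 (0.3 equiv), CH2Cl2, 0 °C to rt
Reagents that add atoms: none
Why: Lewis acid-catalysed dithioacetalisation masks the ring C formyl carbon as the later nucleophile before the second formyl group enters, and the free phenol is untouched.

Step 2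
Reactants: 3 6-(1,3-dithian-2-yl)-2,3-dimethoxyphenol; 4 2-fluorobenzaldehyde
Product: 6 {2-[6-(1,3-dithian-2-yl)-2,3-dimethoxyphenoxy]phenyl}methanol, via aldehyde 5 (not isolated)
Conditions: K2CO3, DMF, 120 °C, N2; then MeOH, NaBH4, 0 °C
Reagents that add atoms: none
Why: Nucleophilic aromatic substitution (SNAr) of the phenoxide on the fluoride activated by the ortho formyl group builds the ring C–O–ring D ether with the dithiane inert to carbonate, and hydride reduction in the same pot turns only the new ring D aldehyde into CH2OH.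

Step 3
Reactants: 7 3-hydroxy-4,5-dimethoxybenzaldehyde; 2 propane-1,3-dithiol
Product: 8 5-(1,3-dithian-2-yl)-2,3-dimethoxyphenol
Conditions: BF3·OEt2 (0.3 equiv), CH2Cl2, 0 °C to rt
Reagents that add atoms: none
Why: The same dithioacetalisation masks the ring A formyl carbon as the nucleophile of the ring closure.

Step 4
Reactants: 8 5-(1,3-dithian-2-yl)-2,3-dimethoxyphenol; 9 4-fluorobenzaldehyde
Product: 11 {4-[5-(1,3-dithian-2-yl)-2,3-dimethoxyphenoxy]phenyl}methanol, via aldehyde 10 (not isolated)
Conditions: K2CO3, DMF, 100 °C, N2; then MeOH, NaBH4, 0 °C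
Reagents that add atoms: none
Why: SNAr on the para-formyl-activated fluoride gives the ring A–O–ring B ether (the phenoxide has only one ortho substituent), and NaBH4 reduction in the same pot leaves the ring B carbon as CH2OH.

Step 5
Reactants: 11 {4-[5-(1,3-dithian-2-yl)-2,3-dimethoxyphenoxy]phenyl}methanol
Product: 12 2-{3-[4-(bromomethyl)phenoxy]-4,5-dimethoxyphenyl}-1,3-dithiane
Conditions: CBr4, PPh3, CH2Cl2, 0 °C
Reagents that add atoms: carbon tetrabromide, BrC(Br)(Br)Br
Why: The Appel reaction converts the primary benzylic alcohol into the bromide under neutral conditions that leave the dithiane and the diaryl ether alone.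

Step 6
Reactants: 6 {2-[6-(1,3-dithian-2-yl)-2,3-dimethoxyphenoxy]phenyl}methanol; 12 2-{3-[4-(bromomethyl)phenoxy]-4,5-dimethoxyphenyl}-1,3-dithiane
Product: 14 {2-[6-(2-{4-[5-(1,3-dithian-2-yl)-2,3-dimethoxyphenoxy]benzyl}-1,3-dithian-2-yl)-2,3-dimethoxyphenoxy]phenyl}methanol, via dilithio dianion 13 (not isolated)
Conditions: n-BuLi (2.1 equiv), THF, −78 to −30 °C; then 12, −78 to −20 °C; H2O
Reagents that add atoms: n-butyllithium, [Li]CCCC (lithium of 13 only; nothing in 14)
Why: Corey–Seebach alkylation: the first equivalent of n-BuLi protects the alcohol as its alkoxide and the second gives the 2-aryl-2-lithio-1,3-dithiane (pKa about 31), whose soft carbanion displaces the benzylic bromide by SN2 faster than it takes the dithiane proton of 12 or than the alkoxide is O-alkylated, so the formyl-derived carbon of ring C is joined to the benzylic carbon of ring B.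

Step 7
Reactants: 14 {2-[6-(2-{4-[5-(1,3-dithian-2-yl)-2,3-dimethoxyphenoxy]benzyl}-1,3-dithian-2-yl)-2,3-dimethoxyphenoxy]phenyl}methanol
Product: 16 2-{2-[2-(chloromethyl)phenoxy]-3,4-dimethoxyphenyl}-2-{4-[5-(1,3-dithian-2-yl)-2,3-dimethoxyphenoxy]benzyl}-1,3-dithiane, via mesylate 15 (not isolated)
Conditions: MsCl, Et3N, CH2Cl2, 0 °C; then LiCl, DMF, rt
Reagents that add atoms: methanesulfonyl chloride, CS(=O)(=O)Cl (mesyl group of 15 only); lithium chloride, [Li+].[Cl-] (chlorine of 16)
Why: Sulfonylation followed by SN2 chloride displacement makes the primary benzylic chloride without acid or oxidant, so both dithianes survive; the chloride is chosen over the bromide because it resists the amide base of the next step better.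

Step 8
Reactants: 16 2-{2-[2-(chloromethyl)phenoxy]-3,4-dimethoxyphenyl}-2-{4-[5-(1,3-dithian-2-yl)-2,3-dimethoxyphenoxy]benzyl}-1,3-dithiane
Product: 18 tetra-O-methyl macrocyclic bis(dithiane) (17-membered ring in which the bridge carbon next to ring A and the bridge carbon next to ring C are each C2 of a 1,3-dithiane), via lithiodithiane 17 (not isolated)
Conditions: LDA (2.5 equiv), THF, −78 °C, 16 added by syringe pump over 8 h (final 1 mM), then to −10 °C; H2O
Reagents that add atoms: lithium diisopropylamide, [Li]N(C(C)C)C(C)C (lithium of 17 only; nothing in 18)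
Why: Proposed new method: the only acidic C–H left is the 2-H of the ring A dithiane (the ring C dithiane is quaternary), LDA removes it faster than it attacks the benzylic chloride at −78 °C, and at 1 mM the unhindered soft carbanion closes the ring by intramolecular SN2 on the ring D chloromethyl carbon, joining two carbons that were both formyl carbons; the closest known reaction types are the intermolecular Corey–Seebach benzylation of 2-aryl-2-lithio-1,3-dithianes and the high-dilution ring closure of protected cyanohydrin anions onto halides to give macrocyclic ketones.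

Step 9
Reactants: 18 tetra-O-methyl macrocyclic bis(dithiane)
Product: 19 tetra-O-methyl ether of the target (both bridges CH2CH2)
Conditions: Raney Ni (W-2, excess), EtOH/THF, reflux
Reagents that add atoms: none
Why: Raney Ni hydrogenolytic desulfurisation (Mozingo reduction) cleaves all four C–S bonds and turns both dithiane carbons into CH2, while aryl methyl ethers and diaryl ethers are stable under these conditions.

Step 10
Reactants: 19 tetra-O-methyl ether of the target
Product: 20 target CNP0114693.0
Conditions: BBr3 (10 equiv), CH2Cl2, −78 °C to rt; then H2O, under argon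
Reagents that add atoms: none
Why: BBr3 ether cleavage removes the four aryl methyl groups as MeBr while the diaryl ethers and the bibenzyl bridges are untouched, and hydrolysis of the aryl borates frees the two catechols; no stereocentre is present at any stage.

**Compound list**

1 | 2-hydroxy-3,4-dimethoxybenzaldehyde | O=Cc1ccc(OC)c(OC)c1O | starting material
2 | propane-1,3-dithiol | SCCCS | starting material
3 | 6-(1,3-dithian-2-yl)-2,3-dimethoxyphenol | COc1ccc(C2SCCCS2)c(O)c1OC | intermediate
4 | 2-fluorobenzaldehyde | O=Cc1ccccc1F | starting material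
5 | 2-[6-(1,3-dithian-2-yl)-2,3-dimethoxyphenoxy]benzaldehyde | COc1ccc(C2SCCCS2)c(Oc2ccccc2C=O)c1OC | intermediate (not isolated)
6 | {2-[6-(1,3-dithian-2-yl)-2,3-dimethoxyphenoxy]phenyl}methanol | COc1ccc(C2SCCCS2)c(Oc2ccccc2CO)c1OC | intermediate
7 | 3-hydroxy-4,5-dimethoxybenzaldehyde | O=Cc1cc(O)c(OC)c(OC)c1 | starting material
8 | 5-(1,3-dithian-2-yl)-2,3-dimethoxyphenol | COc1cc(C2SCCCS2)cc(O)c1OC | intermediate
9 | 4-fluorobenzaldehyde | O=Cc1ccc(F)cc1 | starting material
10 | 4-[5-(1,3-dithian-2-yl)-2,3-dimethoxyphenoxy]benzaldehyde | COc1cc(C2SCCCS2)cc(Oc2ccc(C=O)cc2)c1OC | intermediate (not isolated)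
11 | {4-[5-(1,3-dithian-2-yl)-2,3-dimethoxyphenoxy]phenyl}methanol | COc1cc(C2SCCCS2)cc(Oc2ccc(CO)cc2)c1OC | intermediate
12 | 2-{3-[4-(bromomethyl)phenoxy]-4,5-dimethoxyphenyl}-1,3-dithiane | COc1cc(C2SCCCS2)cc(Oc2ccc(CBr)cc2)c1OC | intermediate
13 | dilithio dianion of 6 (lithium alkoxide and 2-lithio-1,3-dithiane) | [Li+].[Li+].COc1ccc([C-]2SCCCS2)c(Oc2ccccc2C[O-])c1OC | intermediate (not isolated)
14 | {2-[6-(2-{4-[5-(1,3-dithian-2-yl)-2,3-dimethoxyphenoxy]benzyl}-1,3-dithian-2-yl)-2,3-dimethoxyphenoxy]phenyl}methanol | COc1ccc(C2(Cc3ccc(Oc4cc(C5SCCCS5)cc(OC)c4OC)cc3)SCCCS2)c(Oc2ccccc2CO)c1OC | intermediate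
15 | methanesulfonate of 14 | COc1ccc(C2(Cc3ccc(Oc4cc(C5SCCCS5)cc(OC)c4OC)cc3)SCCCS2)c(Oc2ccccc2COS(C)(=O)=O)c1OC | intermediate (not isolated)
16 | 2-{2-[2-(chloromethyl)phenoxy]-3,4-dimethoxyphenyl}-2-{4-[5-(1,3-dithian-2-yl)-2,3-dimethoxyphenoxy]benzyl}-1,3-dithiane | COc1ccc(C2(Cc3ccc(Oc4cc(C5SCCCS5)cc(OC)c4OC)cc3)SCCCS2)c(Oc2ccccc2CCl)c1OC | intermediate
17 | 2-lithio derivative of 16 at the ring A dithiane | [Li+].COc1ccc(C2(Cc3ccc(Oc4cc([C-]5SCCCS5)cc(OC)c4OC)cc3)SCCCS2)c(Oc2ccccc2CCl)c1OC | intermediate (not isolated)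
18 | tetra-O-methyl macrocyclic bis(dithiane), 17-membered ring | COc1cc2cc(c1OC)Oc1ccc(cc1)CC1(SCCCS1)c1ccc(OC)c(OC)c1Oc1ccccc1CC21SCCCS1 | intermediate
19 | tetra-O-methyl ether of the target | COc1cc2cc(c1OC)Oc1ccc(cc1)CCc1ccc(OC)c(OC)c1Oc1ccccc1CC2 | intermediate
20 | CNP0114693.0, macrocyclic bis(bibenzyl) tetraphenol | Oc1cc2cc(c1O)Oc1ccc(cc1)CCc1ccc(O)c(O)c1Oc1ccccc1CC2 | target

**Totals**

Total step count: 10. Longest linear sequence: 8 steps (7 to 8 to 11 to 12 to 14 to 16 to 18 to 19 to 20; steps 3, 4, 5, 6, 7, 8, 9, 10).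

**Three steps most likely to fail, each with a fallback**

Step 8 (ring closure). The risks are oligomerisation, attack of the amide base on the benzylic chloride, and a strained transition state next to the crowded ring C–O–ring D ether. The fallback swaps the order of the two alkylations, so that the ring closes at the bridge between rings B and C, where the electrophile is an unhindered, para-oxygen-activated benzylic chloride. It sets out from 6 (with 11 as partner) and comes back at 18. Appel bromination of 6 (CBr4, PPh3) gives 2-{2-[2-(bromomethyl)phenoxy]-3,4-dimethoxyphenyl}-1,3-dithiane F1. Alcohol 11 with n-BuLi (2.1 equiv, THF, −78 °C) gives the dilithio dianion of 11 F2, which is alkylated at −78 °C by F1 to {4-[5-(2-{2-[6-(1,3-dithian-2-yl)-2,3-dimethoxyphenoxy]benzyl}-1,3-dithian-2-yl)-2,3-dimethoxyphenoxy]phenyl}methanol F3. MsCl/Et3N then LiCl take F3 through the methanesulfonate of F3 F4 to the benzylic chloride of F3 F5. LDA at 1 mM gives the ring C 2-lithio derivative of F5 F6, which closes to 18. F1 is kept cold and meets only the preformed anion, because its own anion would close a seven-membered ring.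

Step 6 (dianion alkylation). The risks are poor solubility or incomplete formation of the dianion, O-alkylation, and proton transfer from the dithiane of 12. The fallback replaces self-protection as the alkoxide by a silyl ether, so that a single carbanion is used. It sets out from 6 and comes back at 14. TBSCl and imidazole in DMF give tert-butyl({2-[6-(1,3-dithian-2-yl)-2,3-dimethoxyphenoxy]benzyl}oxy)dimethylsilane F7. n-BuLi (1.05 equiv, THF, −78 to −30 °C) gives the 2-lithio derivative of F7 F8, which is alkylated by 12 to the tert-butyldimethylsilyl ether of 14 F9. Bu4NF in THF frees 14.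

Step 2 (SNAr of a phenoxide with two ortho substituents on an ortho-substituted fluoride). The risk is low conversion from crowding. The fallback is an Ullmann-type coupling in place of SNAr. It sets out from 3 and comes back at 6: 3 and 2-iodobenzyl alcohol with CuI (10 mol %), picolinic acid and K3PO4 in DMSO at 90 °C give 6 directly, the phenoxide being arylated in preference to the benzylic alcohol. This fallback makes no compound outside the list (F0).

**Further compounds**

F1 | step 8 | 2-{2-[2-(bromomethyl)phenoxy]-3,4-dimethoxyphenyl}-1,3-dithiane | COc1ccc(C2SCCCS2)c(Oc2ccccc2CBr)c1OC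
F2 | step 8 | dilithio dianion of 11 | [Li+].[Li+].COc1cc([C-]2SCCCS2)cc(Oc2ccc(C[O-])cc2)c1OC
F3 | step 8 | {4-[5-(2-{2-[6-(1,3-dithian-2-yl)-2,3-dimethoxyphenoxy]benzyl}-1,3-dithian-2-yl)-2,3-dimethoxyphenoxy]phenyl}methanol | COc1cc(C2(Cc3ccccc3Oc3c(C4SCCCS4)ccc(OC)c3OC)SCCCS2)cc(Oc2ccc(CO)cc2)c1OC
F4 | step 8 | methanesulfonate of F3 | COc1cc(C2(Cc3ccccc3Oc3c(C4SCCCS4)ccc(OC)c3OC)SCCCS2)cc(Oc2ccc(COS(C)(=O)=O)cc2)c1OC
F5 | step 8 | benzylic chloride of F3 | COc1cc(C2(Cc3ccccc3Oc3c(C4SCCCS4)ccc(OC)c3OC)SCCCS2)cc(Oc2ccc(CCl)cc2)c1OC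
F6 | step 8 | ring C 2-lithio derivative of F5 | [Li+].COc1cc(C2(Cc3ccccc3Oc3c([C-]4SCCCS4)ccc(OC)c3OC)SCCCS2)cc(Oc2ccc(CCl)cc2)c1OC
F7 | step 6 | tert-butyl({2-[6-(1,3-dithian-2-yl)-2,3-dimethoxyphenoxy]benzyl}oxy)dimethylsilane | COc1ccc(C2SCCCS2)c(Oc2ccccc2CO[Si](C)(C)C(C)(C)C)c1OC
F8 | step 6 | 2-lithio derivative of F7 | [Li+].COc1ccc([C-]2SCCCS2)c(Oc2ccccc2CO[Si](C)(C)C(C)(C)C)c1OC
F9 | step 6 | tert-butyldimethylsilyl ether of 14 | COc1ccc(C2(Cc3ccc(Oc4cc(C5SCCCS5)cc(OC)c4OC)cc3)SCCCS2)c(Oc2ccccc2CO[Si](C)(C)C(C)(C)C)c1OC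
F0 | step 2 | none | none
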